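## Retrosynthetic overview

- Ring C is the only ring that is built, and it is built last: the O-1–C-2 bond is closed by an enantioselective 6-endo oxa-Michael addition of a 2',6'-dihydroxychalcone, which sets C-2 as S.
- The two ortho OH groups of that chalcone are equivalent, so either one closes to the same flavanone; no protecting groups are needed.
- The chalcone comes from a Claisen–Schmidt condensation of 3,5-diprenyl-4-O-methylphloroacetophenone with 4-hydroxybenzaldehyde (ring B is bought).
- The ketone comes from phloroacetophenone (ring A is bought) by twofold C-prenylation, then selective 4-O-methylation.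

The facial preference of the new catalyst in step 4 cannot be read from precedent. The ligand enantiomer that leads to 2S is assigned by a test reaction, from the CD spectrum of the flavanone (a 2S flavanone has a positive band near 330 nm and a negative band near 290 nm).

Ligand L in step 4 is the C2-symmetric N,N'-dioxide 1,1'-(propane-1,3-diyl)bis[2-[(2,6-diisopropylphenyl)carbamoyl]piperidine 1-oxide], derived from pipecolic acid.

## Route

Step 1
Reactants: 1 2',4',6'-trihydroxyacetophenone (phloroacetophenone); 2 prenyl bromide (1-bromo-3-methylbut-2-ene)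
Product: 4 diprenyl ketone 1-[2,4,6-trihydroxy-3,5-bis(3-methylbut-2-en-1-yl)phenyl]ethanone, via mono-C-prenyl ketone 3 (not isolated)
Conditions: 2 (2.3 equiv), 10% aq KOH (3 equiv), 0 °C → rt, 3 h, N2; then 1 M HCl
Reagents that add atoms: none
Why: Base-mediated C-alkylation of a phloroglucinol phenolate (the classical C-prenylation of acylphloroglucinols): in water the oxygens of the polyanion are hydrogen-bonded, so the soft allylic bromide is attacked by ring carbon at the only two free positions, C-3 then C-5, and keeping 2 near two equivalents limits the dearomatised gem-diprenyl by-products; no stereocentre is formed.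

Step 2
Reactants: 4 1-[2,4,6-trihydroxy-3,5-bis(3-methylbut-2-en-1-yl)phenyl]ethanone
Product: 5 1-[2,6-dihydroxy-4-methoxy-3,5-bis(3-methylbut-2-en-1-yl)phenyl]ethanone
Conditions: Me2SO4 (1.05 equiv), K2CO3 (1.1 equiv), acetone, 0 °C → rt, 6 h, N2
Reagents that add atoms: dimethyl sulfate, COS(=O)(=O)OC
Why: Chemoselective Williamson O-methylation: the 4-OH, para to the acetyl group, is the most acidic phenol, while the two ortho OH groups are deactivated by hydrogen bonding to the carbonyl, so one equivalent of the hard electrophile Me2SO4 in an aprotic solvent methylates O-4 rather than carbon or the ortho oxygens; no stereocentre is formed.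

Step 3
Reactants: 5 1-[2,6-dihydroxy-4-methoxy-3,5-bis(3-methylbut-2-en-1-yl)phenyl]ethanone; 6 4-hydroxybenzaldehyde
Product: 8 (E)-1-[2,6-dihydroxy-4-methoxy-3,5-bis(3-methylbut-2-en-1-yl)phenyl]-3-(4-hydroxyphenyl)prop-2-en-1-one, via aldol adduct 7 (not isolated)
Conditions: 6 (1.5 equiv), 50% aq KOH, EtOH, rt, 48 h, Ar, dark; then ice-cold 1 M HCl to pH 3
Reagents that add atoms: none
Why: Claisen–Schmidt (crossed aldol) condensation: the methyl-ketone enolate of 5 adds to the non-enolisable aldehyde 6 and aldol adduct 7 loses water by E1cB to the conjugated (E)-enone, the favoured alkene geometry, while the strongly basic medium keeps the product as the open-chain phenolate until cold acidification releases the chalcone; no stereocentre remains.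

Step 4
Reactants: 8 (E)-1-[2,6-dihydroxy-4-methoxy-3,5-bis(3-methylbut-2-en-1-yl)phenyl]-3-(4-hydroxyphenyl)prop-2-en-1-one
Product: 9 (2S)-5-hydroxy-2-(4-hydroxyphenyl)-7-methoxy-6,8-bis(3-methylbut-2-en-1-yl)-2,3-dihydro-4H-chromen-4-one
Conditions: Ni(OAc)2·4H2O (10 mol%), ligand L (11 mol%, enantiomer giving 9; precomplexed in THF, 35 °C, 1 h), CH2Cl2/THF 9:1, 0 °C, 36 h, N2; then 5% aq citric acid
Reagents that add atoms: none
Why: Proposed new method: chelation-templated enantioselective 6-endo oxa-Michael cyclisation of an unactivated, unprotected 2',6'-dihydroxychalcone – one of the two equivalent ortho phenols and the carbonyl oxygen bind the chiral N,N'-dioxide–nickel centre as an acylphenolate chelate (acetate takes the proton), which lowers the enone LUMO and fixes the substrate in the octahedral chiral pocket; the other ortho OH, assisted by outer-sphere acetate as general base, then adds to one enantiotopic face of C-β and so sets C-2 as S, the nickel enolate is protonated at C-3 by AcOH and the product chelate is displaced by fresh 8; since 5-hydroxyflavanone formation lies far on the product side, the catalysed reverse reaction that erodes ee with simple 2'-hydroxychalcones is slow, and the neutral B-ring phenol is tolerated because no strong base is present; closest known reaction type: chiral N,N'-dioxide–nickel catalysed intramolecular oxa-Michael addition of ester-activated 2'-hydroxychalcones, and chiral Lewis acid activation of 2'-hydroxychalcones through phenolate/carbonyl chelation in Diels–Alder reactions.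

## Compound list

1 | 1-(2,4,6-trihydroxyphenyl)ethanone (phloroacetophenone) | CC(=O)c1c(O)cc(O)cc1O | starting material
2 | 1-bromo-3-methylbut-2-ene (prenyl bromide) | CC(C)=CCBr | starting material
3 | 1-[2,4,6-trihydroxy-3-(3-methylbut-2-en-1-yl)phenyl]ethanone (forms in the flask, not isolated) | CC(=O)c1c(O)cc(O)c(CC=C(C)C)c1O | intermediate
4 | 1-[2,4,6-trihydroxy-3,5-bis(3-methylbut-2-en-1-yl)phenyl]ethanone | CC(=O)c1c(O)c(CC=C(C)C)c(O)c(CC=C(C)C)c1O | intermediate
5 | 1-[2,6-dihydroxy-4-methoxy-3,5-bis(3-methylbut-2-en-1-yl)phenyl]ethanone | CC(=O)c1c(O)c(CC=C(C)C)c(OC)c(CC=C(C)C)c1O | intermediate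
6 | 4-hydroxybenzaldehyde | O=Cc1ccc(O)cc1 | starting material
7 | 1-[2,6-dihydroxy-4-methoxy-3,5-bis(3-methylbut-2-en-1-yl)phenyl]-3-hydroxy-3-(4-hydroxyphenyl)propan-1-one (racemic aldol adduct, not isolated) | COc1c(CC=C(C)C)c(O)c(C(=O)CC(O)c2ccc(O)cc2)c(O)c1CC=C(C)C | intermediate
8 | (E)-1-[2,6-dihydroxy-4-methoxy-3,5-bis(3-methylbut-2-en-1-yl)phenyl]-3-(4-hydroxyphenyl)prop-2-en-1-one | COc1c(CC=C(C)C)c(O)c(C(=O)/C=C/c2ccc(O)cc2)c(O)c1CC=C(C)C | intermediate
9 | (2S)-5-hydroxy-2-(4-hydroxyphenyl)-7-methoxy-6,8-bis(3-methylbut-2-en-1-yl)-2,3-dihydro-4H-chromen-4-one | COc1c(CC=C(C)C)c(O)c2c(c1CC=C(C)C)O[C@H](c1ccc(O)cc1)CC2=O | target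

## Step count and risks

Total step count: 4. Longest linear sequence: 4 steps (1 → 4 → 5 → 8 → 9).

**Step 1 (twofold C-prenylation).** The yield is expected to be modest, about 30%, because mono-, gem-di- and tri-prenylated products and O-alkylation compete, and 4 is air-sensitive. The fallback puts the prenyl groups on oxygen first and moves them to carbon afterwards. It sets out from 1 and comes back at 5, so step 2 is no longer needed. 1 is methylated at the 4-OH (Me2SO4, K2CO3, acetone) to 1-(2,6-dihydroxy-4-methoxyphenyl)ethanone F1, which can also be bought. Both OH groups are then O-prenylated with 2 (K2CO3, DMF, 60 °C) to 1-[4-methoxy-2,6-bis(3-methylbut-2-en-1-yloxy)phenyl]ethanone F2. Montmorillonite K10 in CH2Cl2 (0 °C → rt) shifts each prenyl group from oxygen to the free ortho carbon, through 1-[2-hydroxy-4-methoxy-3-(3-methylbut-2-en-1-yl)-6-(3-methylbut-2-en-1-yloxy)phenyl]ethanone F3 (not isolated), to give 5.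

**Step 3 (unprotected Claisen–Schmidt).** The phenolate of 6 is a poor electrophile and the ketone reacts as a polyanion, so conversion may be low; 8 can also ring-close to racemic flavanone on work-up. The fallback masks the aldehyde phenol. It sets out from 5 and comes back at 8. 5 is condensed with commercial 4-(methoxymethoxy)benzaldehyde (KOH, EtOH/H2O, rt), through the aldol adduct 1-[2,6-dihydroxy-4-methoxy-3,5-bis(3-methylbut-2-en-1-yl)phenyl]-3-hydroxy-3-[4-(methoxymethoxy)phenyl]propan-1-one F4 (not isolated), to the protected chalcone (E)-1-[2,6-dihydroxy-4-methoxy-3,5-bis(3-methylbut-2-en-1-yl)phenyl]-3-[4-(methoxymethoxy)phenyl]prop-2-en-1-one F5. The acetal is then cleaved with HCl in MeOH at rt, stopped before ring closure, to give 8.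

**Step 4 (new method).** Turnover may stall through product binding, a racemic background cyclisation may compete, or the ee may be unsatisfactory. The ee is measured by HPLC on a polysaccharide column and the configuration by CD. The fallback uses known chemistry. It sets out from 8 and comes back at 9. 8 is cyclised with NaOAc in refluxing EtOH (the standard chalcone–flavanone isomerisation) to racemic 5-hydroxy-2-(4-hydroxyphenyl)-7-methoxy-6,8-bis(3-methylbut-2-en-1-yl)-2,3-dihydro-4H-chromen-4-one F6. F6 is resolved by preparative HPLC on an amylose tris(3,5-dimethylphenylcarbamate) column (hexane/iPrOH) to give 9. The unwanted (2R)-5-hydroxy-2-(4-hydroxyphenyl)-7-methoxy-6,8-bis(3-methylbut-2-en-1-yl)-2,3-dihydro-4H-chromen-4-one F7 is ring-opened back to 8 with KOH in EtOH and recycled.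

## Further compounds

F1 | step 1 | 1-(2,6-dihydroxy-4-methoxyphenyl)ethanone | CC(=O)c1c(O)cc(OC)cc1O
F2 | step 1 | 1-[4-methoxy-2,6-bis(3-methylbut-2-en-1-yloxy)phenyl]ethanone | CC(=O)c1c(OCC=C(C)C)cc(OC)cc1OCC=C(C)C
F3 | step 1 | 1-[2-hydroxy-4-methoxy-3-(3-methylbut-2-en-1-yl)-6-(3-methylbut-2-en-1-yloxy)phenyl]ethanone | CC(=O)c1c(O)c(CC=C(C)C)c(OC)cc1OCC=C(C)C
F4 | step 3 | 1-[2,6-dihydroxy-4-methoxy-3,5-bis(3-methylbut-2-en-1-yl)phenyl]-3-hydroxy-3-[4-(methoxymethoxy)phenyl]propan-1-one | COCOc1ccc(C(O)CC(=O)c2c(O)c(CC=C(C)C)c(OC)c(CC=C(C)C)c2O)cc1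
F5 | step 3 | (E)-1-[2,6-dihydroxy-4-methoxy-3,5-bis(3-methylbut-2-en-1-yl)phenyl]-3-[4-(methoxymethoxy)phenyl]prop-2-en-1-one | COCOc1ccc(/C=C/C(=O)c2c(O)c(CC=C(C)C)c(OC)c(CC=C(C)C)c2O)cc1
F6 | step 4 | racemic 5-hydroxy-2-(4-hydroxyphenyl)-7-methoxy-6,8-bis(3-methylbut-2-en-1-yl)-2,3-dihydro-4H-chromen-4-one | COc1c(CC=C(C)C)c(O)c2c(c1CC=C(C)C)OC(c1ccc(O)cc1)CC2=O
F7 | step 4 | (2R)-5-hydroxy-2-(4-hydroxyphenyl)-7-methoxy-6,8-bis(3-methylbut-2-en-1-yl)-2,3-dihydro-4H-chromen-4-one | COc1c(CC=C(C)C)c(O)c2c(c1CC=C(C)C)O[C@@H](c1ccc(O)cc1)CC2=O
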